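The numbers in the tables are simulated for an exercise, noise included.

The easy setting was the charge. A substrate goes to target, and target can go on to over-reaction product B. I worked in fractions of the charge, and with first-order steps a fraction does not move with the charge, so by hand the step to 0.80 M did nothing. That was my assumption: dusk and midnight changed charge and temperature together and could not test it.

| setting | dusk | midnight | beta | theta |
|---|---|---|---|---|
| substrate | 0.40 M | 0.60 M | 0.80 M | 0.80 M |
| temperature | −16 °C | −8 °C | −20 °C | −5 °C |
| remark | run made earlier | run made earlier |  |  |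
| time |  |  | 12 h | 12 h |

| dusk: time / h | dusk: target / % | midnight: time / h | midnight: target / % |
|---|---|---|---|
| 1.33 | 1.1 | 0.250 | 0 |
| 3.00 | 4.3 | 0.500 | 2.6 |
| 4.00 | 8.0 | 1.00 | 5.9 |
| 6.00 | 10.7 | 2.00 | 14.5 |
| 8.00 | 14.7 | 4.00 | 25.9 |

(standard deviation of a reading: 1 percentage point)

1. which of the two there is more of at the end, beta (over-reaction product B / target)
2. which of the two there is more of at the end, theta (over-reaction product B / target)
3. amount of target at the end, in percent of the substrate charged, beta
4. amount of target at the end, in percent of the substrate charged, theta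

- the earlier runs were read with a standard deviation of 1 percentage point

Temperature came next. Both runs were read at 4.00 h, so dividing one mean rate by the other cancelled the hours:

target in midnight / target in dusk = 25.9 % / 8.0 % = 3.24

I called this the clock factor, the speed-up of the flask from −16 °C to −8 °C, a time–temperature shift factor read from the readings. If the steps speed up alike, a change of temperature rescales the hours, so time was the third setting. Beta lies half that gap below dusk:

beta: 12 h / √3.24 = 6.67 h of dusk time, target 12.0 %

theta: 12 h scaled up from midnight = 18.6 h of midnight time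

Midnight's straight line would give 120 % at that time, more than the charge, so it had to bend. Theta's time stood beyond the last midnight reading, so I committed to 12.0 % for beta and to no figure for theta.

The forecast gave 17 % for beta and 57 % for theta, with target ahead in beta and target ahead in theta: “Target probably still exceeds B, though theta is less certain”.

Beta gave 12.7 % of target and 0.975 % of B. Theta gave 27.1 % of target and 51.6 % of B.

    substrate ⇌ dormant form (K = 0.710, k = 5.90 × 10⁻⁴ min⁻¹, Ea = 89.0 kJ mol⁻¹, ΔH = −42.0 kJ mol⁻¹)
    intermediate ⇌ isomer of the product (K = 2.90, k = 9.40 × 10⁻⁴ min⁻¹, Ea = 88.0 kJ mol⁻¹, ΔH = −12.0 kJ mol⁻¹)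
    target → over-reaction product B (k = 2.50 × 10⁻⁴ min⁻¹, Ea = 87.0 kJ mol⁻¹)
    target → over-reaction product A (k = 7.00 × 10⁻⁷ min⁻¹, Ea = 104 kJ mol⁻¹)
    substrate → intermediate (k = 7.70 × 10⁻⁴ min⁻¹, Ea = 82.0 kJ mol⁻¹)
    intermediate ⇌ target (K = 6.00, k = 0.00170 min⁻¹, Ea = 89.0 kJ mol⁻¹, ΔH = 17.0 kJ mol⁻¹)
    (constants at −20 °C)

Theta's target fell from 35.9 % at 6.00 h to 27.1 % at 12.0 h, and the conversion of target into B is the main reason for the low end value: with that step struck out, theta ends with 70.1 % of target, and target is no longer behind B. By the clock factor, theta's 12 h stand for 109 h of beta time. Beta left to 120 h shows the same order, with target at 23.4 %. Over-reaction product B in that flask stands higher, at 43.3 %.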